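**Retrosynthetic overview**

1. Feature: each dihydropyrano-tropolone (pyran ring C with tropolone ring D, and pyran ring B with tropolone ring A) is a cyclopentane-1,3-dione. One dione oxygen is the pyran O1, and the former C6–C9a bond is widened by the two alkyne carbons of a but-2-ynyl unit (C4a and the methyl-bearing C5); O1–C2–C3–C4 is the tether.
2. Both tropolones are made last and together: 27 ⇐ bis-ketol 25 ⇐ bis-dienone 23, by hydroxylation at C8/C8′ beside each ketone and oxidation.
3. The central C–C bond of the E,E-diene comes from Suzuki coupling of (E)-vinyl iodide 14 (rings C and D) with (E)-vinylboronate 22 (rings A and B), each made from the C2 aldehyde.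
4. Key disconnection, used once per half: intramolecular enone–alkyne [2+2] photocycloaddition and cyclobutene opening, 9 → 11 (ring C, then ring D) and 17 → 19 (ring B, then ring A).
5. Both carbinols come from one Sharpless epoxy alcohol 5 (H or CH3 delivered to C3). Ring order: C and D (step 7), B and A (step 14), union (step 18), tropolones (steps 19–20).

Key step: step 7

**Remarks**

- Bicycle numbering is that of cyclohepta[b]pyran: O1, C2, C3, C4, C4a, C5–C9, C9a.
- Assumption: the two tropolone tautomers (proton on either oxygen) interconvert fast and are one compound; the target SMILES shows one of them.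
- The silyl group is triisopropylsilyl. It is transparent at 254 nm, tolerates the acid of the etherification, and is slow to migrate between oxygens.
- The etherification keeps the carbinol C–O bond, so the configuration set in epoxide 5 is carried unchanged into both halves.
- The photoreaction is run at 254 nm, where the 3-alkoxycyclopentenone absorbs strongly. The dienone product should absorb above about 320 nm, so longer wavelengths are avoided.

**Route**

Step 1
Reactants: 1 prop-2-yn-1-ol; 2 1-bromobut-2-yne
Product: 3 hepta-2,5-diyn-1-ol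
Conditions: CuI (cat.), n-Bu4NCl, K2CO3, DMF, rt
Reagents that add atoms: none
Why: Copper-catalysed alkynyl–propargyl coupling; the copper acetylide of 1 should displace the primary bromide of 2 directly (SN2, no allene), the standard entry to skipped diynes.

Step 2
Reactants: 3 hepta-2,5-diyn-1-ol
Product: 4 (2E)-hept-2-en-5-yn-1-ol
Conditions: NaAlH2(OCH2CH2OMe)2, THF, 0 °C → rt; aqueous work-up
Reagents that add atoms: none
Why: Alkoxide-directed trans-hydroalumination reduces only the propargylic triple bond (the isolated alkyne has no directing oxygen), and protonolysis gives the E-allylic alcohol.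

Step 3
Reactants: 4 (2E)-hept-2-en-5-yn-1-ol
Product: 5 [(2S,3S)-3-(but-2-yn-1-yl)oxiran-2-yl]methanol
Conditions: Ti(OiPr)4 (cat.), L-(+)-diisopropyl tartrate (cat.), t-BuOOH, 4 Å MS, CH2Cl2, −20 °C
Reagents that add atoms: tert-butyl hydroperoxide, CC(C)(C)OO
Why: Sharpless asymmetric epoxidation; with the L-(+)-tartrate ligand an E-allylic alcohol should be epoxidised on the face that gives the (2S,3S)-epoxide, and the alkyne is inert to this oxidant.

Step 4
Reactants: 5 [(2S,3S)-3-(but-2-yn-1-yl)oxiran-2-yl]methanol
Product: 6 (2R)-hept-5-yne-1,2-diol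
Conditions: i-Bu2AlH, PhMe, 0 °C → rt; Rochelle salt work-up
Reagents that add atoms: none
Why: Regioselective reductive opening of a 2,3-epoxy alcohol, in which the aluminium alkoxide activates the epoxide and hydride enters at C3 (1,2-diol mode); C2 is untouched, and its descriptor changes from S to R only because CH2OH now outranks C3.

Step 5
Reactants: 6 (2R)-hept-5-yne-1,2-diol
Product: 7 (2R)-1-[(triisopropylsilyl)oxy]hept-5-yn-2-ol
Conditions: TIPSCl, imidazole, CH2Cl2, 0 °C
Reagents that add atoms: chlorotriisopropylsilane, CC(C)[Si](Cl)(C(C)C)C(C)C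
Why: Sterically controlled silylation; the bulky silyl chloride should take the primary hydroxyl only.

Step 6
Reactants: 7 (2R)-1-[(triisopropylsilyl)oxy]hept-5-yn-2-ol; 8 cyclopentane-1,3-dione
Product: 9 3-({(2R)-1-[(triisopropylsilyl)oxy]hept-5-yn-2-yl}oxy)cyclopent-2-en-1-one
Conditions: 8 (2 equiv), p-TsOH·H2O (cat.), PhH, reflux, Dean–Stark
Reagents that add atoms: none
Why: Acid-catalysed vinylogous esterification (hemiketal formation at a dione carbonyl, then dehydration), driven by azeotropic removal of water; the carbinol C–O bond is not broken, so (R) is retained.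

Step 7
Reactants: 9 3-({(2R)-1-[(triisopropylsilyl)oxy]hept-5-yn-2-yl}oxy)cyclopent-2-en-1-one
Product: 11 (2R)-5-methyl-2-{[(triisopropylsilyl)oxy]methyl}-3,4,8,9-tetrahydrocyclohepta[b]pyran-7(2H)-one, via cyclobutene photoadduct 10 (not isolated)
Conditions: hν (254 nm, quartz), degassed MeCN (0.01 M), −20 °C; then CF3CH2OH, 40 °C, dark
Reagents that add atoms: none
Why: Excitation of the vinylogous ester gives the enone triplet, whose alkoxy-bearing β-carbon (future C9a) attacks the nearer alkyne carbon (future C4a) to close ring C, and the resulting 1,4-biradical (α-keto radical and vinyl radical) collapses to the cis-fused cyclobutene 10, forming the C5–C6 bond. In 10 the bond between the O-bearing quaternary carbon and the carbon α to the ketone lies between a donor and an acceptor, so it should break heterolytically in the hydrogen-bonding fluoro alcohol and give the push–pull dienone directly; ring D thereby grows from five to seven members by taking in the two alkyne carbons. The closest known reaction type is the alkyne version of the de Mayo reaction, an intramolecular enone–alkyne [2+2] photocycloaddition of a vinylogous ester followed by retro-aldol-type cyclobutene opening. Ring C closes in the 6-exo-dig, straight mode, the four-membered ring closes by biradical recombination, and ring D arises by fragmentation and not by a closure. No new stereocentre survives: the two ring-fusion centres of 10 are necessarily cis, both diastereomers converge on 11, and C2 takes no part. The step needs straight closure, which the four-atom tether O1–C2–C3–C4 secures because every crossed alternative would need a seven- or eight-membered ring, and it needs light to reach only the substrate, which the 254 nm line and cold irradiation in MeCN (where 10 should accumulate and is opened later in the dark) are meant to secure.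

Step 8
Reactants: 11 (2R)-5-methyl-2-{[(triisopropylsilyl)oxy]methyl}-3,4,8,9-tetrahydrocyclohepta[b]pyran-7(2H)-one
Product: 12 (2R)-2-(hydroxymethyl)-5-methyl-3,4,8,9-tetrahydrocyclohepta[b]pyran-7(2H)-one
Conditions: n-Bu4NF, AcOH, THF, 0 °C → rt
Reagents that add atoms: none
Why: Fluoride-induced desilylation, buffered with acetic acid so that the enolisable dienone is not exposed to free base.

Step 9
Reactants: 12 (2R)-2-(hydroxymethyl)-5-methyl-3,4,8,9-tetrahydrocyclohepta[b]pyran-7(2H)-one
Product: 13 (2R)-5-methyl-7-oxo-2,3,4,7,8,9-hexahydrocyclohepta[b]pyran-2-carbaldehyde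
Conditions: Dess–Martin periodinane, NaHCO3, CH2Cl2, 0 °C → rt
Reagents that add atoms: none
Why: Dess–Martin oxidation under buffered, non-basic conditions should give the α-alkoxy aldehyde without epimerisation at C2; it is used crude.

Step 10
Reactants: 13 (2R)-5-methyl-7-oxo-2,3,4,7,8,9-hexahydrocyclohepta[b]pyran-2-carbaldehyde
Product: 14 (2R)-2-[(E)-2-iodoethenyl]-5-methyl-3,4,8,9-tetrahydrocyclohepta[b]pyran-7(2H)-one
Conditions: CrCl2, CHI3, THF, 0 °C → rt
Reagents that add atoms: iodoform, IC(I)I
Why: Takai olefination; the geminal dichromium reagent adds to the aldehyde only (the vinylogous-ester ketone is too unreactive) and anti elimination gives the E-vinyl iodide under non-basic conditions.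

Step 11
Reactants: 5 [(2S,3S)-3-(but-2-yn-1-yl)oxiran-2-yl]methanol
Product: 15 (2R,3R)-3-methylhept-5-yne-1,2-diol
Conditions: AlMe3, CH2Cl2–hexane, 0 °C → rt
Reagents that add atoms: trimethylaluminium, C[Al](C)C
Why: Trialkylaluminium opening of a 2,3-epoxy alcohol at C3 with inversion; methyl enters anti to the departing oxygen, which sets C3 as R and gives the 2,3-anti diol that becomes the trans pair of ring B.

Step 12
Reactants: 15 (2R,3R)-3-methylhept-5-yne-1,2-diol
Product: 16 (2R,3R)-3-methyl-1-[(triisopropylsilyl)oxy]hept-5-yn-2-ol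
Conditions: TIPSCl, imidazole, CH2Cl2, 0 °C
Reagents that add atoms: chlorotriisopropylsilane, CC(C)[Si](Cl)(C(C)C)C(C)C
Why: Selective silylation of the primary hydroxyl, as in step 5.

Step 13
Reactants: 16 (2R,3R)-3-methyl-1-[(triisopropylsilyl)oxy]hept-5-yn-2-ol; 8 cyclopentane-1,3-dione
Product: 17 3-({(2R,3R)-3-methyl-1-[(triisopropylsilyl)oxy]hept-5-yn-2-yl}oxy)cyclopent-2-en-1-one
Conditions: 8 (2–3 equiv), p-TsOH·H2O (cat.), PhH, reflux, Dean–Stark
Reagents that add atoms: none
Why: Acid-catalysed vinylogous esterification as in step 6, with retention at C2 because only the dione C–O bond is exchanged.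

Step 14
Reactants: 17 3-({(2R,3R)-3-methyl-1-[(triisopropylsilyl)oxy]hept-5-yn-2-yl}oxy)cyclopent-2-en-1-one
Product: 19 (2R,3R)-3,5-dimethyl-2-{[(triisopropylsilyl)oxy]methyl}-3,4,8,9-tetrahydrocyclohepta[b]pyran-7(2H)-one, via cyclobutene photoadduct 18 (not isolated)
Conditions: hν (254 nm, quartz), degassed MeCN (0.01 M), −20 °C; then CF3CH2OH, 40 °C, dark
Reagents that add atoms: none
Why: The same enone–alkyne [2+2] photocycloaddition and donor–acceptor cyclobutene opening as in step 7 close ring B (6-exo-dig, straight) and expand the cyclopentenone to ring A; the two preset centres C2 and C3 lie in the tether and are not touched.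

Step 15
Reactants: 19 (2R,3R)-3,5-dimethyl-2-{[(triisopropylsilyl)oxy]methyl}-3,4,8,9-tetrahydrocyclohepta[b]pyran-7(2H)-one
Product: 20 (2R,3R)-2-(hydroxymethyl)-3,5-dimethyl-3,4,8,9-tetrahydrocyclohepta[b]pyran-7(2H)-one
Conditions: n-Bu4NF, AcOH, THF, 0 °C → rt
Reagents that add atoms: none
Why: Buffered fluoride desilylation, as in step 8.

Step 16
Reactants: 20 (2R,3R)-2-(hydroxymethyl)-3,5-dimethyl-3,4,8,9-tetrahydrocyclohepta[b]pyran-7(2H)-one
Product: 21 (2R,3R)-3,5-dimethyl-7-oxo-2,3,4,7,8,9-hexahydrocyclohepta[b]pyran-2-carbaldehyde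
Conditions: Dess–Martin periodinane, NaHCO3, CH2Cl2, 0 °C → rt
Reagents that add atoms: none
Why: Buffered Dess–Martin oxidation, as in step 9; the aldehyde is used crude to protect C2.

Step 17
Reactants: 21 (2R,3R)-3,5-dimethyl-7-oxo-2,3,4,7,8,9-hexahydrocyclohepta[b]pyran-2-carbaldehyde
Product: 22 (2R,3R)-3,5-dimethyl-2-[(E)-2-(4,4,5,5-tetramethyl-1,3,2-dioxaborolan-2-yl)ethenyl]-3,4,8,9-tetrahydrocyclohepta[b]pyran-7(2H)-one
Conditions: CrCl2, Cl2CHBpin, LiI, THF, rt
Reagents that add atoms: 2-(dichloromethyl)-4,4,5,5-tetramethyl-1,3,2-dioxaborolane, ClC(Cl)B1OC(C)(C)C(C)(C)O1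
Why: Takai–Utimoto boron olefination; the geminal dichromium species formed from the dihalomethylboronate adds to the aldehyde and eliminates to the E-alkenylboronate under non-basic conditions.

Step 18
Reactants: 14 (2R)-2-[(E)-2-iodoethenyl]-5-methyl-3,4,8,9-tetrahydrocyclohepta[b]pyran-7(2H)-one; 22 (2R,3R)-3,5-dimethyl-2-[(E)-2-(4,4,5,5-tetramethyl-1,3,2-dioxaborolan-2-yl)ethenyl]-3,4,8,9-tetrahydrocyclohepta[b]pyran-7(2H)-one
Product: 23 (2R,3R)-3,5-dimethyl-2-{(1E,3E)-4-[(2R)-5-methyl-7-oxo-2,3,4,7,8,9-hexahydrocyclohepta[b]pyran-2-yl]buta-1,3-dien-1-yl}-3,4,8,9-tetrahydrocyclohepta[b]pyran-7(2H)-one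
Conditions: PdCl2(dppf) (cat.), K3PO4, THF–H2O, degassed, rt → 40 °C
Reagents that add atoms: none
Why: Suzuki–Miyaura coupling of two alkenyl partners with retention of both E geometries; oxidative addition of zerovalent palladium to the vinyl carbon–iodine bond should outpace ionisation of the allylic C–O bonds at this temperature, and the phosphate base is too weak to enolise the dienones to any effect.

Step 19
Reactants: 23 bis-dienone (name as in step 18)
Product: 25 8,8′-dihydroxy derivative of 23 (one hydroxyl on the CH2 beside each ketone; mixture of epimers at C8 and C8′), via disodium bis-enolate 24 (not isolated)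
Conditions: NaN(SiMe3)2 (2.3 equiv), THF, −78 °C (23 added to the base); then 2-(benzenesulfonyl)-3-phenyloxaziridine, −78 °C; AcOH quench
Reagents that add atoms: 2-(benzenesulfonyl)-3-phenyloxaziridine, O=S(=O)(N1OC1c1ccccc1)c1ccccc1
Why: Kinetic deprotonation of each dienone at the α′ CH2 (C8) gives the cross-conjugated enolate, and electrophilic hydroxylation with the Davis oxaziridine puts oxygen on C8; the new carbinol centres are left as a mixture because the next step removes them.

Step 20
Reactants: 25 8,8′-dihydroxy derivative of 23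
Product: 27 target CNP0332980.1 (2R,3R,2′R), via bis-1,2-dione 26 (not isolated)
Conditions: Dess–Martin periodinane, NaHCO3, CH2Cl2, 0 °C → rt; work-up at pH 4–5
Reagents that add atoms: none
Why: Dess–Martin oxidation of each α-ketol gives a 1,2-dione whose neighbouring C9 methylene enolises at once to the 2-hydroxytropone (gain of tropolone aromatic stabilisation), so both tropolones form without a separate dehydrogenation.

**Compound list**

1 | prop-2-yn-1-ol | C#CCO | starting material
2 | 1-bromobut-2-yne | CC#CCBr | starting material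
3 | hepta-2,5-diyn-1-ol | CC#CCC#CCO | intermediate
4 | (2E)-hept-2-en-5-yn-1-ol | CC#CC/C=C/CO | intermediate
5 | [(2S,3S)-3-(but-2-yn-1-yl)oxiran-2-yl]methanol | OC[C@@H]1O[C@H]1CC#CC | intermediate
6 | (2R)-hept-5-yne-1,2-diol | OC[C@H](O)CCC#CC | intermediate
7 | (2R)-1-[(triisopropylsilyl)oxy]hept-5-yn-2-ol | CC(C)[Si](C(C)C)(C(C)C)OC[C@H](O)CCC#CC | intermediate
8 | cyclopentane-1,3-dione | O=C1CCC(=O)C1 | starting material
9 | 3-({(2R)-1-[(triisopropylsilyl)oxy]hept-5-yn-2-yl}oxy)cyclopent-2-en-1-one | CC(C)[Si](C(C)C)(C(C)C)OC[C@H](OC1=CC(=O)CC1)CCC#CC | intermediate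
10 | cyclobutene photoadduct of 9: cyclopentanone, methylcyclobutene and tetrahydropyran sharing the O-bearing quaternary carbon; (R) at the silyloxymethyl carbon; ring fusion cis, two diastereomers | CC1=C2CC[C@H](CO[Si](C(C)C)(C(C)C)C(C)C)OC23CCC(=O)C13 | intermediate
11 | (2R)-5-methyl-2-{[(triisopropylsilyl)oxy]methyl}-3,4,8,9-tetrahydrocyclohepta[b]pyran-7(2H)-one | CC1=CC(=O)CCC2=C1CC[C@H](CO[Si](C(C)C)(C(C)C)C(C)C)O2 | intermediate
12 | (2R)-2-(hydroxymethyl)-5-methyl-3,4,8,9-tetrahydrocyclohepta[b]pyran-7(2H)-one | CC1=CC(=O)CCC2=C1CC[C@H](CO)O2 | intermediate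
13 | (2R)-5-methyl-7-oxo-2,3,4,7,8,9-hexahydrocyclohepta[b]pyran-2-carbaldehyde | CC1=CC(=O)CCC2=C1CC[C@H](C=O)O2 | intermediate
14 | (2R)-2-[(E)-2-iodoethenyl]-5-methyl-3,4,8,9-tetrahydrocyclohepta[b]pyran-7(2H)-one | CC1=CC(=O)CCC2=C1CC[C@H](/C=C/I)O2 | intermediate
15 | (2R,3R)-3-methylhept-5-yne-1,2-diol | OC[C@H](O)[C@H](C)CC#CC | intermediate
16 | (2R,3R)-3-methyl-1-[(triisopropylsilyl)oxy]hept-5-yn-2-ol | CC(C)[Si](C(C)C)(C(C)C)OC[C@H](O)[C@H](C)CC#CC | intermediate
17 | 3-({(2R,3R)-3-methyl-1-[(triisopropylsilyl)oxy]hept-5-yn-2-yl}oxy)cyclopent-2-en-1-one | CC(C)[Si](C(C)C)(C(C)C)OC[C@H](OC1=CC(=O)CC1)[C@H](C)CC#CC | intermediate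
18 | cyclobutene photoadduct of 17: as 10 with the (3R)-methyl group on the pyran ring; ring fusion cis, two diastereomers | CC1=C2C[C@@H](C)[C@H](CO[Si](C(C)C)(C(C)C)C(C)C)OC23CCC(=O)C13 | intermediate
19 | (2R,3R)-3,5-dimethyl-2-{[(triisopropylsilyl)oxy]methyl}-3,4,8,9-tetrahydrocyclohepta[b]pyran-7(2H)-one | CC1=CC(=O)CCC2=C1C[C@@H](C)[C@H](CO[Si](C(C)C)(C(C)C)C(C)C)O2 | intermediate
20 | (2R,3R)-2-(hydroxymethyl)-3,5-dimethyl-3,4,8,9-tetrahydrocyclohepta[b]pyran-7(2H)-one | CC1=CC(=O)CCC2=C1C[C@@H](C)[C@H](CO)O2 | intermediate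
21 | (2R,3R)-3,5-dimethyl-7-oxo-2,3,4,7,8,9-hexahydrocyclohepta[b]pyran-2-carbaldehyde | CC1=CC(=O)CCC2=C1C[C@@H](C)[C@H](C=O)O2 | intermediate
22 | (2R,3R)-3,5-dimethyl-2-[(E)-2-(4,4,5,5-tetramethyl-1,3,2-dioxaborolan-2-yl)ethenyl]-3,4,8,9-tetrahydrocyclohepta[b]pyran-7(2H)-one | CC1=CC(=O)CCC2=C1C[C@@H](C)[C@H](/C=C/B1OC(C)(C)C(C)(C)O1)O2 | intermediate
23 | (2R,3R)-3,5-dimethyl-2-{(1E,3E)-4-[(2R)-5-methyl-7-oxo-2,3,4,7,8,9-hexahydrocyclohepta[b]pyran-2-yl]buta-1,3-dien-1-yl}-3,4,8,9-tetrahydrocyclohepta[b]pyran-7(2H)-one | CC1=CC(=O)CCC2=C1C[C@@H](C)[C@H](/C=C/C=C/[C@H]3CCC4=C(O3)CCC(=O)C=C4C)O2 | intermediate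
24 | disodium bis-enolate of 23 (enolate double bonds C7=C8 and C7′=C8′) | [Na+].[Na+].CC1=CC([O-])=CCC2=C1C[C@@H](C)[C@H](/C=C/C=C/[C@H]3CCC4=C(O3)CC=C([O-])C=C4C)O2 | intermediate
25 | 8,8′-dihydroxy derivative of 23 (epimer mixture at C8 and C8′) | CC1=CC(=O)C(O)CC2=C1C[C@@H](C)[C@H](/C=C/C=C/[C@H]3CCC4=C(O3)CC(O)C(=O)C=C4C)O2 | intermediate
26 | 7,8-dioxo-7′,8′-dioxo derivative of 23 (bis-1,2-dione) | CC1=CC(=O)C(=O)CC2=C1C[C@@H](C)[C@H](/C=C/C=C/[C@H]3CCC4=C(O3)CC(=O)C(=O)C=C4C)O2 | intermediate
27 | CNP0332980.1: bis(dihydropyrano-tropolone) joined C2 to C2′ by an (E,E)-buta-1,3-diene; (2R,3R)-trans in ring B, (2′R) in ring C | Cc1cc(=O)c(O)cc2c1C[C@@H](C)[C@H](/C=C/C=C/[C@H]1CCc3c(C)cc(=O)c(O)cc3O1)O2 | target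

**Totals**

Total step count: 20. Longest linear sequence: 13 steps (steps 1–3, one seven-step branch, steps 18–20).

**Steps most likely to fail**

1. Step 7 (the same concern holds for step 14).
   - What may go wrong: the enone triplet may add inefficiently to the unactivated alkyne. The cyclobutene may be lost to a photochemical 1,3-acyl shift before it is opened. The dienone may be photodegraded if ring opening already occurs under the lamp.
   - Fallback: an alkene partner in the photoreaction, with the missing unsaturation restored afterwards. It sets out from 9 and comes back at 11.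
   - Semi-hydrogenation of 9 (H2, Pd/CaCO3 poisoned with Pb(OAc)2, quinoline, EtOAc) should give 3-({(2R,5Z)-1-[(triisopropylsilyl)oxy]hept-5-en-2-yl}oxy)cyclopent-2-en-1-one F1.
   - Its intramolecular enone–alkene [2+2] photocycloaddition (hν > 300 nm, Pyrex, MeCN) is the best-established variant for 3-alkenyloxy enones and leads to a photostable saturated ketone, the tricyclic alkoxycyclobutane F2.
   - TMSOTf/Et3N (CH2Cl2, −78 → 0 °C) should trigger the de Mayo-type retro-aldol fragmentation of the donor–acceptor bond with O-silylation; loss of a proton from the oxocarbenium ion gives the ring-expanded trimethylsilyl enol ether F3, whose silyl enol ether is regiodefined at C6=C7.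
   - Saegusa–Ito oxidation (Pd(OAc)2, MeCN, rt) then introduces the C5=C6 double bond and gives 11; any positional isomer of the ring enol ether should equilibrate to the conjugated push–pull dienone on silica.

2. Step 19.
   - What may go wrong: enolisation may not be regioselective (extended enolate through C9 or the C5 methyl instead of the α′ enolate), or the second hydroxylation may be incomplete on a molecule carrying two enolates.
   - Fallback: non-basic, metal-mediated α′-oxidation. It sets out from 23 and comes back at 25.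
   - Mn(OAc)3 in refluxing benzene, known to acetoxylate enones and β-alkoxy enones at the α′ carbon, should give the 8,8′-diacetoxy derivative of 23 F4.
   - Methanolysis (K2CO3, MeOH, 0 °C, degassed) then gives 25.

3. Step 13 (less severe at step 6).
   - What may go wrong: condensation of the hindered, β-branched secondary alcohol may be slow, which leaves time for acid-promoted loss of the silyl group and for self-condensation of the dione.
   - Fallback: nucleophilic vinylic substitution under basic conditions, again with retention. It sets out from 8 and 16 and comes back at 17.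
   - 8 with (COCl)2 and catalytic DMF in CH2Cl2 gives 3-chlorocyclopent-2-en-1-one F5.
   - 16 with LiN(SiMe3)2 in THF at −78 °C gives lithium (2R,3R)-3-methyl-1-[(triisopropylsilyl)oxy]hept-5-yn-2-olate F6; the lithium counter-ion and low temperature are chosen to suppress O-to-O silyl migration.
   - Addition of F6 to F5 and loss of chloride (−78 → 0 °C) gives 17.

**Further compounds**

F1 | step 7 | 3-({(2R,5Z)-1-[(triisopropylsilyl)oxy]hept-5-en-2-yl}oxy)cyclopent-2-en-1-one | CC(C)[Si](C(C)C)(C(C)C)OC[C@H](OC1=CC(=O)CC1)CC/C=C\C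
F2 | step 7 | tricyclic alkoxycyclobutane photoadduct of F1 (diastereomer mixture at the cyclobutane carbons) | CC1C2CC[C@H](CO[Si](C(C)C)(C(C)C)C(C)C)OC23CCC(=O)C13
F3 | step 7 | (2R)-5-methyl-2-{[(triisopropylsilyl)oxy]methyl}-7-[(trimethylsilyl)oxy]-2,3,4,5,8,9-hexahydrocyclohepta[b]pyran | CC1C=C(O[Si](C)(C)C)CCC2=C1CC[C@H](CO[Si](C(C)C)(C(C)C)C(C)C)O2
F4 | step 19 | 8,8′-diacetoxy derivative of 23 (epimer mixture at C8 and C8′) | CC1=CC(=O)C(OC(C)=O)CC2=C1C[C@@H](C)[C@H](/C=C/C=C/[C@H]3CCC4=C(O3)CC(OC(C)=O)C(=O)C=C4C)O2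
F5 | step 13 | 3-chlorocyclopent-2-en-1-one | O=C1C=C(Cl)CC1
F6 | step 13 | lithium (2R,3R)-3-methyl-1-[(triisopropylsilyl)oxy]hept-5-yn-2-olate | [Li+].CC(C)[Si](C(C)C)(C(C)C)OC[C@H]([O-])[C@H](C)CC#CC
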